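## Retrosynthetic overview

1. Ring numbering: cyclohexene C1 (carries the side chain through C7), C2 (carries CH3), C3, C4, C5, C6 (gem-dimethyl); the chromene is numbered in the usual way.
2. The pyran ring of the chromene is closed last: C3=C4 by ring-closing metathesis of diene 20, and O1–C2 with the (S) centre by palladium-catalysed asymmetric allylic O-alkylation of vinylphenol 19 with the C20 allylic carbonate 16.
3. The C20 chain comes from the C7–C8 bond: β-cyclogeranyl sulfone 9 is alkylated with the (E,E)-bromide 13 made from geraniol, which brings in the (E)-trisubstituted alkene ready-made.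
4. The cyclohexene is the first ring formed, in one flask, by a [3+3] annulation of methyl acetoacetate with prenyl bromide that makes C3–C4 and C1–C6; enol triflate formation and methyl cross-coupling then turn the β-keto ester into the C1=C2(CH3) alkene.
5. Enabling feature: C6 is a quaternary gem-dimethyl carbon (the site of a tertiary cation) and C4–C5–C6 is a prenyl unit, while C3–C2–C1–C7 is the carbon chain of acetoacetate; the six ring atoms therefore split into a 1,3-dielectrophile and a 1,3-dinucleophile of matched polarity.

Key step: step 1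

The enantiomer of the Trost ligand that gives the (S)-ether from the (E)-carbonate in step 14 is assigned by a model run with geranyl methyl carbonate.

## Route

Step 1
Reactants: 1 methyl acetoacetate; 2 prenyl bromide (1-bromo-3-methylbut-2-ene)
Product: 4 methyl 2,2-dimethyl-6-oxocyclohexane-1-carboxylate, via methyl 7-methyl-3-oxooct-6-enoate 3 (not isolated)
Conditions: NaH, THF, 0 °C; n-BuLi, 0 °C; 2, 0 °C to rt; HCl (1 equiv, Et2O); THF evaporated, CH2Cl2; SnCl4 (2.5 equiv), 0 °C to rt
Reagents that add atoms: none
Why: γ-Alkylation of the acetoacetate dianion is followed in the same flask by a Lewis-acid cation–olefin cyclisation: the γ-carbanion (the more basic, less delocalised terminus) displaces bromide from the primary carbon of 2 by SN2 (bond C3–C4), and once one equivalent of HCl has returned the β-keto ester 3, SnCl4 chelates its two carbonyl groups, the trisubstituted alkene is protonated (or hydrochlorinated and re-ionised) at C5 to the tertiary cation at the future gem-dimethyl carbon C6, and the chelated tin enolate captures it through its α-carbon (bond C1–C6). Both stages are close-precedent reaction types on this very substrate pair (dianion γ-alkylation with allylic halides; SnCl4-promoted cyclisation of olefinic β-keto esters), and only their telescoping is new. The one ring closes 6-endo-trig at the alkene (6-enolendo at the nucleophile), Markovnikov protonation ruling out the 5-exo alternative, which would need a secondary cation. The only new stereocentre, C1 of 4, forms racemic and is of no consequence because it becomes sp2 in step 2. The selectivities needed are γ- over α-alkylation (secured by the dianion), SN2 over SN2' (primary, unhindered carbon of 2) and C- over O-capture of the cation (secured by tin chelation, which ties up the enol oxygen). The polarity match of primary allylic carbon with γ-carbanion and of tertiary cation with α-carbon places the gem-dimethyl group next to the ester-bearing carbon and nowhere else.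

Step 2
Reactants: 4 methyl 2,2-dimethyl-6-oxocyclohexane-1-carboxylate
Product: 5 methyl 6,6-dimethyl-2-[(trifluoromethylsulfonyl)oxy]cyclohex-1-ene-1-carboxylate
Conditions: NaH, Et2O, 0 °C; Tf2O, 0 °C
Reagents that add atoms: triflic anhydride, O=S(=O)(OS(=O)(=O)C(F)(F)F)C(F)(F)F
Why: Enol triflate formation from the sodium enolate of a β-keto ester, which can enolise only between the two carbonyl groups, so the position of the future tetrasubstituted C1=C2 alkene is fixed without a regiochemical choice.

Step 3
Reactants: 5 methyl 6,6-dimethyl-2-[(trifluoromethylsulfonyl)oxy]cyclohex-1-ene-1-carboxylate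
Product: 6 methyl 2,6,6-trimethylcyclohex-1-ene-1-carboxylate (methyl β-cyclogeranate)
Conditions: Fe(acac)3 (5 mol%), MeMgBr (1.3 equiv), THF/NMP, −30 °C
Reagents that add atoms: methylmagnesium bromide, C[Mg]Br
Why: Iron-catalysed Kumada-type cross-coupling of an electron-poor alkenyl triflate with a methyl Grignard reagent, fast enough at −30 °C to leave the hindered ester alone, should replace the triflate by the C2 methyl group with the double bond held in place.

Step 4
Reactants: 6 methyl 2,6,6-trimethylcyclohex-1-ene-1-carboxylate
Product: 7 (2,6,6-trimethylcyclohex-1-en-1-yl)methanol (β-cyclogeraniol)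
Conditions: i-Bu2AlH (2.5 equiv), CH2Cl2, −78 to 0 °C; aqueous potassium sodium tartrate
Reagents that add atoms: none
Why: Hydride reduction of the ester to the primary allylic alcohol; the twisted, fully substituted enoate is a poor conjugate acceptor, so only 1,2-reduction is expected.

Step 5
Reactants: 7 (2,6,6-trimethylcyclohex-1-en-1-yl)methanol
Product: 9 phenyl (2,6,6-trimethylcyclohex-1-en-1-yl)methyl sulfone, via β-cyclogeranyl bromide 8 (not isolated)
Conditions: PBr3 (0.4 equiv), pyridine (0.2 equiv), Et2O, 0 °C; then PhSO2Na (2.5 equiv), DMF, rt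
Reagents that add atoms: sodium benzenesulfinate, [Na+].[O-]S(=O)c1ccccc1; phosphorus tribromide, BrP(Br)Br (supplies only the bromine of 8)
Why: Conversion of the allylic alcohol into the bromide with PBr3 followed by SN2 S-alkylation of the sulfinate in the same flask, so the labile allylic bromide is never stored; attack by sulfur at the primary carbon is expected over attack by oxygen or allylic transposition to the neopentyl-like ring carbon.

Step 6
Reactants: 10 geraniol
Product: 11 benzyl (2E)-3,7-dimethylocta-2,6-dienyl ether (geranyl benzyl ether)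
Conditions: NaH, BnBr, n-Bu4NI (cat.), THF, 0 °C to rt
Reagents that add atoms: benzyl bromide, BrCc1ccccc1
Why: Williamson ether synthesis on the primary allylic alkoxide, which masks the alcohol as a group that step 10 removes together with the sulfone.

Step 7
Reactants: 11 benzyl (2E)-3,7-dimethylocta-2,6-dienyl ether
Product: 12 (2E,6E)-8-(benzyloxy)-2,6-dimethylocta-2,6-dien-1-ol
Conditions: SeO2 (cat.), t-BuOOH, salicylic acid (cat.), CH2Cl2, rt
Reagents that add atoms: tert-butyl hydroperoxide, CC(C)(C)OO
Why: Catalytic selenium dioxide allylic oxidation (ene reaction followed by [2,3]-sigmatropic rearrangement) should attack the more electron-rich distal trisubstituted alkene, and there the (E)-methyl group, giving the (E)-allylic alcohol, while the proximal alkene is deactivated by its allylic oxygen.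

Step 8
Reactants: 12 (2E,6E)-8-(benzyloxy)-2,6-dimethylocta-2,6-dien-1-ol
Product: 13 benzyl (2E,6E)-8-bromo-3,7-dimethylocta-2,6-dienyl ether
Conditions: PBr3 (0.4 equiv), Et2O, 0 °C
Reagents that add atoms: phosphorus tribromide, BrP(Br)Br
Why: Bromination of the primary allylic alcohol with PBr3 at 0 °C is expected to proceed without allylic transposition or loss of alkene geometry.

Step 9
Reactants: 9 phenyl (2,6,6-trimethylcyclohex-1-en-1-yl)methyl sulfone; 13 benzyl (2E,6E)-8-bromo-3,7-dimethylocta-2,6-dienyl ether
Product: 14 benzyl (2E,6E)-3,7-dimethyl-9-(phenylsulfonyl)-9-(2,6,6-trimethylcyclohex-1-en-1-yl)nona-2,6-dienyl ether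
Conditions: n-BuLi, THF, −78 °C; 13, −78 to −20 °C
Reagents that add atoms: none
Why: Alkylation of the α-sulfonyl carbanion by SN2 at the primary allylic bromide (sulfone coupling of the Julia type) is a standard union of terpenoid units and forms C7–C8; the sulfone-bearing carbon becomes a racemic stereocentre that step 10 erases.

Step 10
Reactants: 14 benzyl (2E,6E)-3,7-dimethyl-9-(phenylsulfonyl)-9-(2,6,6-trimethylcyclohex-1-en-1-yl)nona-2,6-dienyl ether
Product: 15 (2E,6E)-3,7-dimethyl-9-(2,6,6-trimethylcyclohex-1-en-1-yl)nona-2,6-dien-1-ol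
Conditions: Li, EtNH2, THF, −78 °C; NH4Cl
Reagents that add atoms: none
Why: Dissolving-metal reduction should cleave the allylic C–S bond and the benzylic C–O bond in one operation, the allyl anion being protonated at the less hindered exocyclic carbon so that the tetrasubstituted ring alkene stays in place, while the isolated alkenes are not reduced at −78 °C.

Step 11
Reactants: 15 (2E,6E)-3,7-dimethyl-9-(2,6,6-trimethylcyclohex-1-en-1-yl)nona-2,6-dien-1-ol
Product: 16 methyl (2E,6E)-3,7-dimethyl-9-(2,6,6-trimethylcyclohex-1-en-1-yl)nona-2,6-dienyl carbonate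
Conditions: ClCO2Me, pyridine, CH2Cl2, 0 °C
Reagents that add atoms: methyl chloroformate, COC(=O)Cl
Why: Acylation of the primary allylic alcohol with a chloroformate gives the carbonate, a leaving group that releases its own base (methoxide) on ionisation in step 14.

Step 12
Reactants: 17 2,5-dihydroxybenzaldehyde
Product: 18 5-[(tert-butyldimethylsilyl)oxy]-2-hydroxybenzaldehyde
Conditions: TBSCl (1.05 equiv), imidazole, CH2Cl2, 0 °C
Reagents that add atoms: tert-butyldimethylsilyl chloride, CC(C)(C)[Si](C)(C)Cl
Why: Selective silylation of the 5-hydroxyl group, because the 2-hydroxyl group is tied up in a hydrogen bond to the formyl group and is the less nucleophilic of the two.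

Step 13
Reactants: 18 5-[(tert-butyldimethylsilyl)oxy]-2-hydroxybenzaldehyde
Product: 19 4-[(tert-butyldimethylsilyl)oxy]-2-vinylphenol
Conditions: Ph3PCH3Br, KOt-Bu (2.3 equiv), THF, 0 °C to rt
Reagents that add atoms: methyltriphenylphosphonium bromide, C[P+](c1ccccc1)(c1ccccc1)c1ccccc1.[Br-]
Why: Wittig methylenation of the aldehyde, the first equivalent of base being consumed by the phenol, whose phenoxide slows but does not prevent the olefination; the electron-rich vinylphenol is used without storage.

Step 14
Reactants: 16 methyl (2E,6E)-3,7-dimethyl-9-(2,6,6-trimethylcyclohex-1-en-1-yl)nona-2,6-dienyl carbonate; 19 4-[(tert-butyldimethylsilyl)oxy]-2-vinylphenol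
Product: 20 tert-butyl{4-{[(3S,6E)-3,7-dimethyl-9-(2,6,6-trimethylcyclohex-1-en-1-yl)nona-1,6-dien-3-yl]oxy}-3-vinylphenoxy}dimethylsilane
Conditions: Pd2(dba)3·CHCl3 (1 mol%), Trost ligand (3 mol%, the enantiomer that gives the (S)-ether), CH2Cl2, rt
Reagents that add atoms: none
Why: Palladium-catalysed asymmetric allylic alkylation (Tsuji–Trost reaction with the Trost ligand): ionisation of 16 gives a π-allylpalladium complex whose two faces interconvert through the η1-complex at the unsubstituted terminus, and the chiral pocket of the ligand directs the phenol of 19 (deprotonated by the released methoxide) to one face of the more substituted terminus, which sets C2 as (S) and gives the branched tertiary ether, the outcome established for simple phenols with geranyl-type carbonates; the weakly acidic, alkoxy-substituted phenol makes the ether a poor leaving group, so the kinetic product should not re-ionise.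

Step 15
Reactants: 20 tert-butyl{4-{[(3S,6E)-3,7-dimethyl-9-(2,6,6-trimethylcyclohex-1-en-1-yl)nona-1,6-dien-3-yl]oxy}-3-vinylphenoxy}dimethylsilane
Product: 21 tert-butyldimethyl{[(2S)-2-methyl-2-[(3E)-4-methyl-6-(2,6,6-trimethylcyclohex-1-en-1-yl)hex-3-en-1-yl]-2H-chromen-6-yl]oxy}silane
Conditions: first-generation Grubbs catalyst RuCl2(PCy3)2(=CHPh) (5 mol%), CH2Cl2 (0.01 M), 40 °C
Reagents that add atoms: none
Why: Ring-closing metathesis between the styrene and the vinyl group releases ethylene and closes the pyran ring without touching the adjacent quaternary stereocentre; the first-generation catalyst is chosen because it engages monosubstituted alkenes only and should leave the trisubstituted and the tetrasubstituted alkene alone.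

Step 16
Reactants: 21 tert-butyldimethyl{[(2S)-2-methyl-2-[(3E)-4-methyl-6-(2,6,6-trimethylcyclohex-1-en-1-yl)hex-3-en-1-yl]-2H-chromen-6-yl]oxy}silane
Product: 22 (2S)-2-methyl-2-[(3E)-4-methyl-6-(2,6,6-trimethylcyclohex-1-en-1-yl)hex-3-en-1-yl]-2H-chromen-6-ol
Conditions: TBAF, AcOH, THF, 0 °C
Reagents that add atoms: none
Why: Fluoride cleavage of the aryl silyl ether, buffered with acetic acid so that the air-sensitive chromenol is not exposed to base, should give the target with the stereocentre and all three alkenes unchanged.

## Compound list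

1 | methyl acetoacetate | COC(=O)CC(C)=O | starting material
2 | prenyl bromide (1-bromo-3-methylbut-2-ene) | CC(C)=CCBr | starting material
3 | methyl 7-methyl-3-oxooct-6-enoate | COC(=O)CC(=O)CCC=C(C)C | intermediate
4 | methyl 2,2-dimethyl-6-oxocyclohexane-1-carboxylate (racemic) | COC(=O)C1C(=O)CCCC1(C)C | intermediate
5 | methyl 6,6-dimethyl-2-[(trifluoromethylsulfonyl)oxy]cyclohex-1-ene-1-carboxylate | COC(=O)C1=C(OS(=O)(=O)C(F)(F)F)CCCC1(C)C | intermediate
6 | methyl 2,6,6-trimethylcyclohex-1-ene-1-carboxylate | COC(=O)C1=C(C)CCCC1(C)C | intermediate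
7 | (2,6,6-trimethylcyclohex-1-en-1-yl)methanol | CC1=C(CO)C(C)(C)CCC1 | intermediate
8 | 2-(bromomethyl)-1,3,3-trimethylcyclohex-1-ene (β-cyclogeranyl bromide) | CC1=C(CBr)C(C)(C)CCC1 | intermediate
9 | phenyl (2,6,6-trimethylcyclohex-1-en-1-yl)methyl sulfone | CC1=C(CS(=O)(=O)c2ccccc2)C(C)(C)CCC1 | intermediate
10 | geraniol | CC(C)=CCC/C(C)=C/CO | starting material
11 | benzyl (2E)-3,7-dimethylocta-2,6-dienyl ether | CC(C)=CCC/C(C)=C/COCc1ccccc1 | intermediate
12 | (2E,6E)-8-(benzyloxy)-2,6-dimethylocta-2,6-dien-1-ol | OC/C(C)=C/CC/C(C)=C/COCc1ccccc1 | intermediate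
13 | benzyl (2E,6E)-8-bromo-3,7-dimethylocta-2,6-dienyl ether | BrC/C(C)=C/CC/C(C)=C/COCc1ccccc1 | intermediate
14 | benzyl (2E,6E)-3,7-dimethyl-9-(phenylsulfonyl)-9-(2,6,6-trimethylcyclohex-1-en-1-yl)nona-2,6-dienyl ether (racemic at C9) | CC1=C(C(C/C(C)=C/CC/C(C)=C/COCc2ccccc2)S(=O)(=O)c2ccccc2)C(C)(C)CCC1 | intermediate
15 | (2E,6E)-3,7-dimethyl-9-(2,6,6-trimethylcyclohex-1-en-1-yl)nona-2,6-dien-1-ol | CC1=C(CC/C(C)=C/CC/C(C)=C/CO)C(C)(C)CCC1 | intermediate
16 | methyl (2E,6E)-3,7-dimethyl-9-(2,6,6-trimethylcyclohex-1-en-1-yl)nona-2,6-dienyl carbonate | CC1=C(CC/C(C)=C/CC/C(C)=C/COC(=O)OC)C(C)(C)CCC1 | intermediate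
17 | 2,5-dihydroxybenzaldehyde | O=Cc1cc(O)ccc1O | starting material
18 | 5-[(tert-butyldimethylsilyl)oxy]-2-hydroxybenzaldehyde | O=Cc1cc(O[Si](C)(C)C(C)(C)C)ccc1O | intermediate
19 | 4-[(tert-butyldimethylsilyl)oxy]-2-vinylphenol | C=Cc1cc(O[Si](C)(C)C(C)(C)C)ccc1O | intermediate
20 | tert-butyl{4-{[(3S,6E)-3,7-dimethyl-9-(2,6,6-trimethylcyclohex-1-en-1-yl)nona-1,6-dien-3-yl]oxy}-3-vinylphenoxy}dimethylsilane | CC1=C(CC/C(C)=C/CC[C@@](C)(C=C)Oc2ccc(O[Si](C)(C)C(C)(C)C)cc2C=C)C(C)(C)CCC1 | intermediate
21 | tert-butyldimethyl{[(2S)-2-methyl-2-[(3E)-4-methyl-6-(2,6,6-trimethylcyclohex-1-en-1-yl)hex-3-en-1-yl]-2H-chromen-6-yl]oxy}silane | CC1=C(CC/C(C)=C/CC[C@@]2(C)C=Cc3cc(O[Si](C)(C)C(C)(C)C)ccc3O2)C(C)(C)CCC1 | intermediate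
22 | (2S)-2-methyl-2-[(3E)-4-methyl-6-(2,6,6-trimethylcyclohex-1-en-1-yl)hex-3-en-1-yl]-2H-chromen-6-ol | CC1=C(CC/C(C)=C/CC[C@@]2(C)C=Cc3cc(O)ccc3O2)C(C)(C)CCC1 | target

## Step count and risks

Total step count: 16 steps.
Longest linear sequence: 11 steps (steps 1, 2, 3, 4, 5, 9, 10, 11, 14, 15, 16).

The three steps most likely to fail:

**Step 14.** The phenol may attack the primary terminus of the π-allyl complex, the tertiary ether may re-ionise and drift to the linear ether, or the two π-allyl faces may be told apart too poorly, so that regiochemistry or enantiopurity is lost. The fallback sets out from 15 and comes back at 21. Alcohol 15 is oxidised with MnO2 (CH2Cl2, rt) to (2E,6E)-3,7-dimethyl-9-(2,6,6-trimethylcyclohex-1-en-1-yl)nona-2,6-dienal F1. F1 is condensed with commercial 4-[(tert-butyldimethylsilyl)oxy]phenol (PhB(OH)2, AcOH, toluene, reflux with removal of water). Through an ortho-quinone methide and an oxa-6π electrocyclisation this should give racemic tert-butyldimethyl{[2-methyl-2-[(3E)-4-methyl-6-(2,6,6-trimethylcyclohex-1-en-1-yl)hex-3-en-1-yl]-2H-chromen-6-yl]oxy}silane F2. Preparative chromatography on a chiral stationary phase then delivers the (S)-enantiomer 21, and step 16 follows. Steps 11 to 15 fall away, at the price of half of the material.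

**Step 1.** Residual THF and the lithium and sodium halides may bind SnCl4 so that the cyclisation stalls at 3, or the cation may be captured by the enol oxygen to give a cyclic enol ether. The fallback sets out from 3 and comes back at 4. The alkylation stage is worked up with aqueous acid and 3 is isolated. Hg(OCOCF3)2 in MeNO2 at 0 °C, then aqueous NaCl, should give by mercury-initiated cyclisation (the enol carbon opens the mercurinium ion at its tertiary carbon) methyl 3-(chloromercurio)-2,2-dimethyl-6-oxocyclohexane-1-carboxylate F3. Radical demercuration with n-Bu3SnH and AIBN (toluene, rt) returns 4.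

**Step 10.** The allyl anion formed on C–S cleavage may be protonated at the ring carbon, which moves the ring double bond into the exocyclic position, or the debenzylation may stay incomplete. The fallback sets out from 14 and comes back at 15. PdCl2(dppp) (cat.) and LiEt3BH in THF at 0 °C reduce the allylic sulfone through a π-allylpalladium hydride that delivers hydrogen to the less hindered exocyclic terminus, giving benzyl (2E,6E)-3,7-dimethyl-9-(2,6,6-trimethylcyclohex-1-en-1-yl)nona-2,6-dienyl ether F4. The benzyl group is then removed with lithium naphthalenide LiC10H8 (THF, −25 °C) to give 15.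

Further compounds
F1 | step 14 | (2E,6E)-3,7-dimethyl-9-(2,6,6-trimethylcyclohex-1-en-1-yl)nona-2,6-dienal | CC1=C(CC/C(C)=C/CC/C(C)=C/C=O)C(C)(C)CCC1
F2 | step 14 | racemic tert-butyldimethyl{[2-methyl-2-[(3E)-4-methyl-6-(2,6,6-trimethylcyclohex-1-en-1-yl)hex-3-en-1-yl]-2H-chromen-6-yl]oxy}silane | CC1=C(CC/C(C)=C/CCC2(C)C=Cc3cc(O[Si](C)(C)C(C)(C)C)ccc3O2)C(C)(C)CCC1
F3 | step 1 | methyl 3-(chloromercurio)-2,2-dimethyl-6-oxocyclohexane-1-carboxylate | COC(=O)C1C(=O)CCC([Hg]Cl)C1(C)C
F4 | step 10 | benzyl (2E,6E)-3,7-dimethyl-9-(2,6,6-trimethylcyclohex-1-en-1-yl)nona-2,6-dienyl ether | CC1=C(CC/C(C)=C/CC/C(C)=C/COCc2ccccc2)C(C)(C)CCC1
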